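Start from an invariant of the reaction: take each unit of reagent consumed to convert one unit of substrate of either hand, so the reagent charged bounds the total product. In Wednesday's, Thursday's and Friday's it is the limiting reagent by charge, and the question is how much of it ends up as left-handed product.

| flask | left-handed substrate | right-handed substrate | reagent | free catalyst | temperature | remark | time |
|---|---|---|---|---|---|---|---|
| east | 0.29 M | 0.29 M | 0.54 equiv | 0.55 mol% | 20 °C | run made earlier |  |
| north-east | 0.29 M | 0.29 M | 1.2 equiv | 0.55 mol% | 40 °C | run made earlier |  |
| Wednesday's | 0.29 M | 0.29 M | 0.800 equiv | 0.55 mol% | 25 °C |  | 50 h |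
| Thursday's | 0.29 M | 0.29 M | 0.800 equiv | 0.55 mol% | 40 °C |  | 50 h |
| Friday's | 0.29 M | 0.29 M | 0.800 equiv | 0.55 mol% | 55 °C |  | 50 h |

| run | time / h | left-handed product / % | left-handed substrate / % |
|---|---|---|---|
| east | 5.00 | 18 | 34 |
| east | 15.0 | 24 | 28 |
| east | 25.0 | 24 | 25 |
| east | 40.0 | 29 | 25 |
| north-east | 1.33 | 36 | 15 |
| north-east | 4.00 | 44 | 4 |
| north-east | 8.00 | 49 | 4 |
| north-east | 20.0 | 47 | 1 |

(each reading ± 1.5 percentage points)

1. the best flask by amount of left-handed product, in percent of the left-handed substrate and right-handed substrate together charged; "all alike" if 1.5 percentage points covers them all (Wednesday's / Thursday's / Friday's / all alike)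
2. amount of left-handed product at the end, in percent of the left-handed substrate and right-handed substrate together charged, Wednesday's
3. amount of left-handed product at the end, in percent of the left-handed substrate and right-handed substrate together charged, Thursday's
4. amount of left-handed product at the end, in percent of the left-handed substrate and right-handed substrate together charged, Friday's

Climb the ladder of times, fastest first. In the north-east run at 40 °C, left-handed product reads 36% after 1.33 h. In the east run, colder at 20 °C, it reads 18% after 5.00 h. Wednesday's, the coldest new flask, gets 3.33 times the 15.0 h after which the east readings level off, so I expect the reaction to finish before the reading in each new flask.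

The next rung is the stop. From 15.0 h to 40.0 h the east run keeps 25% or more of left-handed substrate, and its left-handed product averages 25.7%. With 1.2 equiv of reagent, the same catalyst loading and a warmer bath, the north-east run takes left-handed substrate down to 1% by 20.0 h. Two settings differ between these runs, so this is a reading and not a proof: I read the east stop as the 0.54 equiv of reagent used up.

Scaling that plateau by reagent charged gives 38.0% at 0.800 equiv. Call this the reagent ceiling: the left-handed product standing once the charged reagent is used, taken as proportional to the reagent charged while left-handed substrate remains. The scatter of the readings carries into it as 1.3 percentage points. This is my reckoning, and it assumes that temperature leaves the share of reagent unchanged.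

The forecast gives 38.5%, 39% and 39% for Wednesday's, Thursday's and Friday's, with the verdict all alike, by a different route: “At 0.80 equiv the ceiling is therefore about 0.48 × 80 ≈ 38–40%.”

The flasks give 38.8%, 38.5% and 38.0% for Wednesday's, Thursday's and Friday's, beside my reagent ceiling of 38.0%, and the verdict is all alike.

    2 free catalyst ⇌ resting dimer (K = 6900 L mol⁻¹, k = 140 L mol⁻¹ min⁻¹, Ea = 36.0 kJ mol⁻¹, ΔH = −50.0 kJ mol⁻¹)
    reagent + free catalyst + right-handed substrate → free catalyst + right-handed product (k = 4.20 L² mol⁻² min⁻¹, Ea = 63.0 kJ mol⁻¹)
    reagent + free catalyst + left-handed substrate → free catalyst + left-handed product (k = 210 L² mol⁻² min⁻¹, Ea = 43.0 kJ mol⁻¹)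
    free catalyst → spent catalyst (k = 1.40 × 10⁻⁵ min⁻¹, Ea = 117 kJ mol⁻¹)
    (constants at 40 °C)

In Friday's flask at 0.192 h, the reagent was used by the left-handed step 22 times as fast as by the right-handed step. At 50.0 h, 0% of the reagent's charge stood in that flask, beside 96% of the right-handed substrate charged. A neighbour of Friday's with 0.480 equiv of reagent has a reagent ceiling of 22.8%, and it gave 23.1%.

Readings and results are calculated with made-up constants; noise was put on by code.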